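**Plan**

- Retrosynthesis: the silyl and acyl groups are removed, the C4–O bond is traced back by inversion to the 2,4-cis carbinol and this to a (2S)-flavanone. Ring C is then cut at C4–C4a (acylation of the arene) and at O1–C2 (etherification with inversion).
- The ring A phenol that remains is cut at C8–C8a, C6–C7 and C4a–C8a into a 3-silyloxycyclobutenone (it supplies C8a, C6, C5, C4a) and a prenylated methyl ynol ether (C8, C7).
- Enabling feature: ring A is a phloroglucinol whose three oxygens all differ (O1 of ring C, 5-OH, 7-OMe). The prenyl group sits on C8 between C8a–O1 and C7–OMe, and C4a is the only other ring carbon that must later bear carbon. A cyclobutenone/ynol ether benzannulation lays down exactly this 1-hydroxy-2-alkyl-3-alkoxy-5-oxy pattern.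
- Forward: ring A is built first, the C2–C3–C4 chain carrying ring B is attached at O1, and ring C closes last at C4–C4a.
- Stereochemistry: C2 comes from an (R)-benzylic carbinol (catalytic asymmetric allylation) that is inverted in the etherification. C4 comes from substrate-controlled hydride addition (2,4-cis) followed by Mitsunobu inversion (2,4-trans).

Key step: step 4

Remark: the SMILES is read as the (2S,4R) isomer, with the 4-hydroxyphenyl group at C2 and the hydroxyl at C4 trans on ring C; prenyl means 3-methylbut-2-en-1-yl.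

**Route**

Step 1
Reactants: 1 chloroacetaldehyde dimethyl acetal; 2 prenyl bromide
Product: 4 1-methoxy-5-methylhex-4-en-1-yne, via sodium methoxyacetylide 3 (not isolated)
Conditions: NaNH2 (3.2 equiv), liq. NH3, −33 °C; then 2, −33 °C; NH4Cl, pentane extraction, distillation
Reagents that add atoms: none
Why: Excess NaNH2 should eliminate HCl and methanol from the chloroacetal and deprotonate the methoxyacetylene formed, and the sodium acetylide is then C-alkylated by the primary allylic bromide in an SN2 reaction (one-pot elimination–alkylation synthesis of 1-alkoxy-1-alkynes).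

Step 2
Reactants: 5 3-ethoxycyclobut-2-en-1-one
Product: 6 cyclobutane-1,3-dione
Conditions: 1 M aq. HCl, THF, 0 °C → rt; freeze-drying, stored cold
Reagents that add atoms: water, O
Why: Acid hydrolysis of a vinylogous ester (addition of water at C3, loss of ethanol) should free the 1,3-dione, which is used promptly because it is only moderately stable.

Step 3
Reactants: 6 cyclobutane-1,3-dione
Product: 7 3-(triisopropylsilyloxy)cyclobut-2-en-1-one
Conditions: TIPSOTf (1.05 equiv), Et3N, CH2Cl2, −78 → 0 °C
Reagents that add atoms: triisopropylsilyl trifluoromethanesulfonate, CC(C)[Si](C(C)C)(C(C)C)OS(=O)(=O)C(F)(F)F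
Why: O-Silylation of the acidic enol form of a cyclic 1,3-diketone with a silyl triflate and an amine base should give the vinylogous silyl ester, the bulky triisopropylsilyl group being chosen for stability in the thermal step and later.

Step 4
Reactants: 7 3-(triisopropylsilyloxy)cyclobut-2-en-1-one; 4 1-methoxy-5-methylhex-4-en-1-yne
Product: 12 3-methoxy-2-(3-methylbut-2-en-1-yl)-5-(triisopropylsilyloxy)phenol, via vinylketene 8 (not isolated), via vinylcyclobutenone 9 (not isolated), via dienylketene 10 (not isolated), via cyclohexadienone 11 (not isolated)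
Conditions: 4 (2 equiv), toluene, 110 °C, sealed tube
Reagents that add atoms: none
Why: Proposed new method: thermal four-electron electrocyclic opening of 7 should give the 3-silyloxy vinylketene 8, which adds the ynol ether 4 in a [2+2] cycloaddition (C8–C8a and C6–C7 formed) to give the 4-vinylcyclobutenone 9, and a second four-electron opening gives the dienylketene 10, which cyclises to the cyclohexadienone 11 and enolises to the phenol 12. The closest known reaction type is the Danheiser benzannulation of alkyl- or aryl-substituted cyclobutenones with alkoxy- and silyloxyalkynes to resorcinol monoethers; a 3-silyloxycyclobutenone, and with it the phloroglucinol oxygenation pattern, is the extension proposed here. Ring A closes by six-electron electrocyclisation of the cis-dienylketene, which forms C4a–C8a, and no stereocentre is created because 11 aromatises. The step needs the regiochemistry in which the prenyl-bearing β-carbon of the ynol ether bonds to the ketene carbonyl carbon, and the matched polarisation of the electrophilic ketene carbon and the nucleophilic β-carbon of the oxygen-substituted alkyne secures it. It also needs the ketene to choose the alkyne over the trisubstituted prenyl alkene, which the far higher nucleophilicity of the ynol ether ensures, while the methyl ynol ether has no β-hydrogen for retro-ene loss at this temperature. The silyloxy group is cross-conjugated to the ketene and should not quench its electrophilicity, and the excess of 4 limits O-acylation of 12 by 8.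

Step 5
Reactants: 13 4-hydroxybenzaldehyde
Product: 14 4-formylphenyl pivalate
Conditions: PivCl, Et3N, DMAP (cat.), CH2Cl2, 0 °C → rt
Reagents that add atoms: pivaloyl chloride, CC(C)(C)C(=O)Cl
Why: DMAP-catalysed acylation of the phenol should install an electron-withdrawing, hindered ester that later disfavours benzylic ionisation at C2.

Step 6
Reactants: 14 4-formylphenyl pivalate
Product: 15 4-[(1R)-1-hydroxybut-3-en-1-yl]phenyl pivalate
Conditions: allylSnBu3 (1.3 equiv), (R)-BINOL (20 mol %), Ti(OiPr)4 (10 mol %), 4 Å molecular sieves, CH2Cl2, −20 °C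
Reagents that add atoms: allyltributylstannane, C=CC[Sn](CCCC)(CCCC)CCCC
Why: Keck asymmetric allylation, in which the chiral BINOL–titanium Lewis acid is expected to expose the Re face of the aryl aldehyde to the allylstannane and so set the (R)-carbinol, under neutral conditions that spare the aryl ester.

Step 7
Reactants: 15 4-[(1R)-1-hydroxybut-3-en-1-yl]phenyl pivalate
Product: 17 4-[(1R)-1,3-dihydroxypropyl]phenyl pivalate, via hydroxy aldehyde 16 (not isolated)
Conditions: O3, CH2Cl2/MeOH (4:1), −78 °C; then NaBH4, −78 → 0 °C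
Reagents that add atoms: ozone, [O-][O+]=O
Why: Ozonolysis with reductive borohydride work-up should cleave the terminal alkene to the primary alcohol without touching the carbinol centre; it is done here because the prenyl alkene is not yet in the molecule.

Step 8
Reactants: 17 4-[(1R)-1,3-dihydroxypropyl]phenyl pivalate
Product: 18 4-[(1R)-3-(tert-butyldimethylsilyloxy)-1-hydroxypropyl]phenyl pivalate
Conditions: TBSCl (1.05 equiv), imidazole, CH2Cl2, 0 °C
Reagents that add atoms: tert-butyldimethylsilyl chloride, CC(C)(C)[Si](C)(C)Cl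
Why: Silylation should select the unhindered primary hydroxyl over the secondary benzylic one, leaving the latter free for the etherification.

Step 9
Reactants: 12 3-methoxy-2-(3-methylbut-2-en-1-yl)-5-(triisopropylsilyloxy)phenol; 18 4-[(1R)-3-(tert-butyldimethylsilyloxy)-1-hydroxypropyl]phenyl pivalate
Product: 19 4-[(1S)-3-(tert-butyldimethylsilyloxy)-1-[3-methoxy-2-(3-methylbut-2-en-1-yl)-5-(triisopropylsilyloxy)phenoxy]propyl]phenyl pivalate
Conditions: PPh3, DIAD, toluene, 0 °C → rt
Reagents that add atoms: none
Why: Mitsunobu etherification, in which the phenol displaces the oxyphosphonium of the benzylic carbinol by SN2, so that the (R) centre becomes the (S) centre that is C2 of the flavan, the pivaloyloxy group on ring B disfavouring ionisation and loss of configuration.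

Step 10
Reactants: 19 silyl ether from step 9
Product: 20 4-[(1S)-3-hydroxy-1-[3-methoxy-2-(3-methylbut-2-en-1-yl)-5-(triisopropylsilyloxy)phenoxy]propyl]phenyl pivalate
Conditions: CSA (10 mol %), MeOH/CH2Cl2 (1:1), 0 °C
Reagents that add atoms: none
Why: Acid-catalysed methanolysis should remove the primary alkyl silyl ether selectively, since aryl triisopropylsilyl ethers resist mild acid and the pivalate, aryl ether and prenyl alkene are inert under these conditions.

Step 11
Reactants: 20 primary alcohol from step 10
Product: 22 (3S)-3-[3-methoxy-2-(3-methylbut-2-en-1-yl)-5-(triisopropylsilyloxy)phenoxy]-3-[4-(pivaloyloxy)phenyl]propanoic acid, via aldehyde 21 (not isolated)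
Conditions: TEMPO (20 mol %), PhI(OAc)2 (2.2 equiv), MeCN/H2O (1:1), rt
Reagents that add atoms: water, O
Why: Oxoammonium-mediated oxidation (TEMPO with PhI(OAc)2 in aqueous acetonitrile) should take the primary alcohol through the aldehyde hydrate to the acid in a non-basic medium, which avoids β-elimination of the aryloxide and leaves the trisubstituted alkene and the aryl ethers alone.

Step 12
Reactants: 22 acid from step 11
Product: 24 4-[(2S)-7-methoxy-8-(3-methylbut-2-en-1-yl)-4-oxo-5-(triisopropylsilyloxy)-3,4-dihydro-2H-chromen-2-yl]phenyl pivalate, via mixed anhydride 23 (not isolated)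
Conditions: TFAA (1.5 equiv), CH2Cl2, −20 → 0 °C; cold aq. NaHCO3
Reagents that add atoms: none
Why: Intramolecular Friedel–Crafts acylation through the mixed trifluoroacetic anhydride, for which the trioxygenated ring A should be nucleophilic enough without a Lewis acid; C4a (para to the methoxyl) is the only carbon that can close the six-membered ring C, and C2 is not involved.

Step 13
Reactants: 24 (2S)-flavanone from step 12
Product: 25 4-[(2S,4S)-4-hydroxy-7-methoxy-8-(3-methylbut-2-en-1-yl)-5-(triisopropylsilyloxy)-3,4-dihydro-2H-chromen-2-yl]phenyl pivalate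
Conditions: NaBH4, THF/MeOH (4:1), −10 °C
Reagents that add atoms: none
Why: Borohydride reduction, in which hydride should add axially to the half-chair with the 2-aryl group equatorial, placing the new hydroxyl equatorial and cis to the aryl group (4S), at a temperature too low for ring opening to the chalcone.

Step 14
Reactants: 25 cis-flavan-4-ol from step 13
Product: 26 (2S,4R)-7-methoxy-8-(3-methylbut-2-en-1-yl)-2-[4-(pivaloyloxy)phenyl]-5-(triisopropylsilyloxy)-3,4-dihydro-2H-chromen-4-yl benzoate
Conditions: PPh3, DIAD, PhCO2H, THF, −20 °C → rt; chromatography on Et3N-deactivated silica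
Reagents that add atoms: benzoic acid, O=C(O)c1ccccc1
Why: Mitsunobu inversion, in which benzoate should displace the oxyphosphonium from the face opposite to it and turn 4S into 4R, and even if the electron-rich benzylic centre ionises, axial capture of the cation is expected to lead to the same 2,4-trans ester.

Step 15
Reactants: 26 benzoate from step 14
Product: 27 (2S,4R)-2-(4-hydroxyphenyl)-7-methoxy-8-(3-methylbut-2-en-1-yl)-5-(triisopropylsilyloxy)-3,4-dihydro-2H-chromen-4-ol
Conditions: LiOH·H2O (4 equiv), THF/H2O (3:1), 0 °C → rt; aq. NH4Cl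
Reagents that add atoms: none
Why: Saponification by acyl–oxygen cleavage should remove the benzoate with retention at C4 together with the aryl pivalate, and it is run while O5 is still silylated so that no ortho-phenoxide can expel the C4 ester, any solvolysis in the aqueous medium leading again to the alcohol.

Step 16
Reactants: 27 silyl ether from step 15
Product: 28 (2S,4R)-2-(4-hydroxyphenyl)-7-methoxy-8-(3-methylbut-2-en-1-yl)-3,4-dihydro-2H-chromene-4,5-diol (target)
Conditions: TBAF (1.2 equiv), AcOH (1.2 equiv), THF, 0 °C; pH 7 buffer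
Reagents that add atoms: none
Why: Fluoride cleavage of the aryl silyl ether, buffered with acetic acid, should release the 5-hydroxyl without acid or strong base reaching the ionisable C4 carbinol.

**Compound list**

1 | chloroacetaldehyde dimethyl acetal | COC(CCl)OC | starting material
2 | prenyl bromide | CC(C)=CCBr | starting material
3 | sodium methoxyacetylide (formed in situ) | [Na+].[C-]#COC | intermediate
4 | 1-methoxy-5-methylhex-4-en-1-yne | COC#CCC=C(C)C | intermediate
5 | 3-ethoxycyclobut-2-en-1-one | CCOC1=CC(=O)C1 | starting material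
6 | cyclobutane-1,3-dione | O=C1CC(=O)C1 | intermediate
7 | 3-(triisopropylsilyloxy)cyclobut-2-en-1-one | O=C1C=C(O[Si](C(C)C)(C(C)C)C(C)C)C1 | intermediate
8 | 3-(triisopropylsilyloxy)buta-1,3-dien-1-one (vinylketene, formed in situ) | O=C=CC(=C)O[Si](C(C)C)(C(C)C)C(C)C | intermediate
9 | 3-methoxy-2-(3-methylbut-2-en-1-yl)-4-[1-(triisopropylsilyloxy)ethenyl]cyclobut-2-en-1-one (racemic, formed in situ) | O=C1C(CC=C(C)C)=C(OC)C1C(=C)O[Si](C(C)C)(C(C)C)C(C)C | intermediate
10 | (3E)-3-methoxy-2-(3-methylbut-2-en-1-yl)-5-(triisopropylsilyloxy)hexa-1,3,5-trien-1-one (dienylketene, formed in situ) | O=C=C(CC=C(C)C)/C(OC)=C\C(=C)O[Si](C(C)C)(C(C)C)C(C)C | intermediate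
11 | 3-methoxy-2-(3-methylbut-2-en-1-yl)-5-(triisopropylsilyloxy)cyclohexa-2,4-dien-1-one (formed in situ) | O=C1CC(O[Si](C(C)C)(C(C)C)C(C)C)=CC(OC)=C1CC=C(C)C | intermediate
12 | 3-methoxy-2-(3-methylbut-2-en-1-yl)-5-(triisopropylsilyloxy)phenol | COc1cc(O[Si](C(C)C)(C(C)C)C(C)C)cc(O)c1CC=C(C)C | intermediate
13 | 4-hydroxybenzaldehyde | O=Cc1ccc(O)cc1 | starting material
14 | 4-formylphenyl pivalate | CC(C)(C)C(=O)Oc1ccc(C=O)cc1 | intermediate
15 | 4-[(1R)-1-hydroxybut-3-en-1-yl]phenyl pivalate | C=CC[C@@H](O)c1ccc(OC(=O)C(C)(C)C)cc1 | intermediate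
16 | 4-[(1R)-1-hydroxy-3-oxopropyl]phenyl pivalate (formed in situ) | O=CC[C@@H](O)c1ccc(OC(=O)C(C)(C)C)cc1 | intermediate
17 | 4-[(1R)-1,3-dihydroxypropyl]phenyl pivalate | OCC[C@@H](O)c1ccc(OC(=O)C(C)(C)C)cc1 | intermediate
18 | 4-[(1R)-3-(tert-butyldimethylsilyloxy)-1-hydroxypropyl]phenyl pivalate | CC(C)(C)[Si](C)(C)OCC[C@@H](O)c1ccc(OC(=O)C(C)(C)C)cc1 | intermediate
19 | 4-[(1S)-3-(tert-butyldimethylsilyloxy)-1-[3-methoxy-2-(3-methylbut-2-en-1-yl)-5-(triisopropylsilyloxy)phenoxy]propyl]phenyl pivalate | COc1cc(O[Si](C(C)C)(C(C)C)C(C)C)cc(O[C@@H](CCO[Si](C)(C)C(C)(C)C)c2ccc(OC(=O)C(C)(C)C)cc2)c1CC=C(C)C | intermediate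
20 | 4-[(1S)-3-hydroxy-1-[3-methoxy-2-(3-methylbut-2-en-1-yl)-5-(triisopropylsilyloxy)phenoxy]propyl]phenyl pivalate | COc1cc(O[Si](C(C)C)(C(C)C)C(C)C)cc(O[C@@H](CCO)c2ccc(OC(=O)C(C)(C)C)cc2)c1CC=C(C)C | intermediate
21 | 4-[(1S)-1-[3-methoxy-2-(3-methylbut-2-en-1-yl)-5-(triisopropylsilyloxy)phenoxy]-3-oxopropyl]phenyl pivalate (formed in situ) | COc1cc(O[Si](C(C)C)(C(C)C)C(C)C)cc(O[C@@H](CC=O)c2ccc(OC(=O)C(C)(C)C)cc2)c1CC=C(C)C | intermediate
22 | (3S)-3-[3-methoxy-2-(3-methylbut-2-en-1-yl)-5-(triisopropylsilyloxy)phenoxy]-3-[4-(pivaloyloxy)phenyl]propanoic acid | COc1cc(O[Si](C(C)C)(C(C)C)C(C)C)cc(O[C@@H](CC(=O)O)c2ccc(OC(=O)C(C)(C)C)cc2)c1CC=C(C)C | intermediate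
23 | mixed anhydride of 22 with trifluoroacetic acid (formed in situ) | COc1cc(O[Si](C(C)C)(C(C)C)C(C)C)cc(O[C@@H](CC(=O)OC(=O)C(F)(F)F)c2ccc(OC(=O)C(C)(C)C)cc2)c1CC=C(C)C | intermediate
24 | 4-[(2S)-7-methoxy-8-(3-methylbut-2-en-1-yl)-4-oxo-5-(triisopropylsilyloxy)-3,4-dihydro-2H-chromen-2-yl]phenyl pivalate | COc1cc(O[Si](C(C)C)(C(C)C)C(C)C)c2c(c1CC=C(C)C)O[C@H](c1ccc(OC(=O)C(C)(C)C)cc1)CC2=O | intermediate
25 | 4-[(2S,4S)-4-hydroxy-7-methoxy-8-(3-methylbut-2-en-1-yl)-5-(triisopropylsilyloxy)-3,4-dihydro-2H-chromen-2-yl]phenyl pivalate | COc1cc(O[Si](C(C)C)(C(C)C)C(C)C)c2c(c1CC=C(C)C)O[C@H](c1ccc(OC(=O)C(C)(C)C)cc1)C[C@@H]2O | intermediate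
26 | (2S,4R)-7-methoxy-8-(3-methylbut-2-en-1-yl)-2-[4-(pivaloyloxy)phenyl]-5-(triisopropylsilyloxy)-3,4-dihydro-2H-chromen-4-yl benzoate | COc1cc(O[Si](C(C)C)(C(C)C)C(C)C)c2c(c1CC=C(C)C)O[C@H](c1ccc(OC(=O)C(C)(C)C)cc1)C[C@H]2OC(=O)c1ccccc1 | intermediate
27 | (2S,4R)-2-(4-hydroxyphenyl)-7-methoxy-8-(3-methylbut-2-en-1-yl)-5-(triisopropylsilyloxy)-3,4-dihydro-2H-chromen-4-ol | COc1cc(O[Si](C(C)C)(C(C)C)C(C)C)c2c(c1CC=C(C)C)O[C@H](c1ccc(O)cc1)C[C@H]2O | intermediate
28 | (2S,4R)-2-(4-hydroxyphenyl)-7-methoxy-8-(3-methylbut-2-en-1-yl)-3,4-dihydro-2H-chromene-4,5-diol | COc1cc(O)c2c(c1CC=C(C)C)O[C@H](c1ccc(O)cc1)C[C@H]2O | target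

**Step count**

Total step count: 16.
Longest linear sequence: 12 steps (13 to 28, steps 5–16).

**Steps most likely to fail**

Step 4 (Proposed new method). The vinylogous silyl ester may resist electrocyclic opening, the silyloxy vinylketene may oligomerise or acylate the product phenol faster than it adds the ynol ether, or the cycloaddition may lose its regiochemistry. The fallback builds ring A from a preformed phloroglucinol by known chemistry, setting out from prenyl bromide 2 and commercial 5-methoxybenzene-1,3-diol F1. Monosilylation (TIPSCl 1 equiv, imidazole, DMF) would give 3-methoxy-5-(triisopropylsilyloxy)phenol F2, and MOMCl/iPr2NEt would give the methoxymethyl ether F3. Directed ortho-lithiation (n-BuLi, THF, 0 °C) should occur between the OMOM and OMe groups, the only site flanked by two coordinating substituents, because the bulky silyl ether shields its own neighbours. Transmetalation with CuBr·SMe2 and alkylation with 2 would give the prenylated arene F4. Mild acid methanolysis of the acetal (HCl cat., MeOH, 0 °C) returns to the route at phenol 12.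

Step 12. The trifluoroacetic acid released may add to the prenyl alkene, or the C2–O1 bond may ionise and the acid fragment to a cinnamate, before acylation at the hindered C4a is complete. The fallback forms the C4–C4a bond without acid by a photochemical acyl shift and resolves C2 afterwards, setting out from phenol 12 and aldehyde 14. Doebner condensation of 14 with malonic acid (pyridine, cat. β-alanine, 90 °C) would give (E)-3-[4-(pivaloyloxy)phenyl]prop-2-enoic acid F5, and DCC/DMAP esterification with 12 the aryl cinnamate F6. Photo-Fries rearrangement (hν 300 nm, benzene) should move the acyl group to the free ortho carbon and give the 2'-hydroxychalcone F7, to be separated from any para isomer. NaOAc in EtOH at reflux would close ring C by oxa-Michael addition to the racemic flavanone F8. Asymmetric transfer hydrogenation with RuCl[(S,S)-TsDPEN](p-cymene) and HCO2H/Et3N should reduce only the (2S) enantiomer (kinetic resolution, at most half of the material) and leave the (2R)-flavanone F9 behind. The route is rejoined at the cis alcohol 25.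

Step 14. Activation of the hindered, doubly ortho-oxygenated benzylic alcohol may end in loss of a C3 proton (flav-3-ene) or in unselective capture of the benzylic cation, and the benzoate may solvolyse on isolation. The fallback sets C4 by reagent control at the ketone stage, setting out from flavanone 24. Corey–Bakshi–Shibata reduction with (S)-2-methyl-CBS-oxazaborolidine and catecholborane (toluene, −78 °C; catecholborane spares the prenyl alkene) should deliver hydride to the face that gives the (4R) carbinol, the trans alcohol F10. LiOH (THF/H2O, 0 °C) would then remove the pivalate, and the route is rejoined at 27.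

**Further compounds**

F1 | step 4 | 5-methoxybenzene-1,3-diol | COc1cc(O)cc(O)c1
F2 | step 4 | 3-methoxy-5-(triisopropylsilyloxy)phenol | COc1cc(O)cc(O[Si](C(C)C)(C(C)C)C(C)C)c1
F3 | step 4 | [3-methoxy-5-(methoxymethoxy)phenoxy]triisopropylsilane | COCOc1cc(OC)cc(O[Si](C(C)C)(C(C)C)C(C)C)c1
F4 | step 4 | [3-methoxy-5-(methoxymethoxy)-4-(3-methylbut-2-en-1-yl)phenoxy]triisopropylsilane | COCOc1cc(O[Si](C(C)C)(C(C)C)C(C)C)cc(OC)c1CC=C(C)C
F5 | step 12 | (E)-3-[4-(pivaloyloxy)phenyl]prop-2-enoic acid | CC(C)(C)C(=O)Oc1ccc(/C=C/C(=O)O)cc1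
F6 | step 12 | 3-methoxy-2-(3-methylbut-2-en-1-yl)-5-(triisopropylsilyloxy)phenyl (E)-3-[4-(pivaloyloxy)phenyl]prop-2-enoate | COc1cc(O[Si](C(C)C)(C(C)C)C(C)C)cc(OC(=O)/C=C/c2ccc(OC(=O)C(C)(C)C)cc2)c1CC=C(C)C
F7 | step 12 | 4-[(E)-3-[2-hydroxy-4-methoxy-3-(3-methylbut-2-en-1-yl)-6-(triisopropylsilyloxy)phenyl]-3-oxoprop-1-en-1-yl]phenyl pivalate | COc1cc(O[Si](C(C)C)(C(C)C)C(C)C)c(C(=O)/C=C/c2ccc(OC(=O)C(C)(C)C)cc2)c(O)c1CC=C(C)C
F8 | step 12 | racemic 4-[7-methoxy-8-(3-methylbut-2-en-1-yl)-4-oxo-5-(triisopropylsilyloxy)-3,4-dihydro-2H-chromen-2-yl]phenyl pivalate | COc1cc(O[Si](C(C)C)(C(C)C)C(C)C)c2c(c1CC=C(C)C)OC(c1ccc(OC(=O)C(C)(C)C)cc1)CC2=O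
F9 | step 12 | 4-[(2R)-7-methoxy-8-(3-methylbut-2-en-1-yl)-4-oxo-5-(triisopropylsilyloxy)-3,4-dihydro-2H-chromen-2-yl]phenyl pivalate | COc1cc(O[Si](C(C)C)(C(C)C)C(C)C)c2c(c1CC=C(C)C)O[C@@H](c1ccc(OC(=O)C(C)(C)C)cc1)CC2=O
F10 | step 14 | 4-[(2S,4R)-4-hydroxy-7-methoxy-8-(3-methylbut-2-en-1-yl)-5-(triisopropylsilyloxy)-3,4-dihydro-2H-chromen-2-yl]phenyl pivalate | COc1cc(O[Si](C(C)C)(C(C)C)C(C)C)c2c(c1CC=C(C)C)O[C@H](c1ccc(OC(=O)C(C)(C)C)cc1)C[C@H]2O
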